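**Retrosynthetic overview**
- Endgame: the enal comes last, by SeO2 then MnO2 oxidation of a 2-isopropenyl group. The (R)-carbinol and its angelate come from a 5-acetyl group by transfer hydrogenation and mixed-anhydride acylation.
- Key disconnection O1–C2. The run C3(OAc)–C2(O1)–C1′ (C1′ = the exocyclic carbon that becomes C(=CH2)CHO) is the retron of a 2,3-epoxy alcohol. O1 and C3 sit ortho on the benzene ring (C7a, C3a), and the 5-acetyl group is para to O1.
- Precursor: a cis-oxirane across C2–C3 (a ring not in the target), a tertiary hydroxyl on C1′, and the phenol masked as its acetate. Catalytic base walks the oxirane to C1′–C2, hands the acetyl group from O1 to O–C3, and lets O1 close the dihydrofuran ring (O1, C2, C3, C3a, C7a).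
- The precursor comes from 4′-hydroxy-3′-iodoacetophenone by acetylation, Sonogashira coupling with 2-methylbut-3-yn-2-ol, Lindlar reduction and Jacobsen epoxidation (the only source of the two ring stereocentres).
- Ring order: benzene ring (bought), then oxirane C2–C3, then oxirane C1′–C2 and the dihydrofuran ring in the key step.

Key step: step 5

Remark: 1-(4-hydroxy-3-iodophenyl)ethan-1-one, 2-methylbut-3-yn-2-ol and angelic acid are taken as commercial. Locants O1, C2, C3, C3a, C7a are those of the benzofuran; C1′ is the exocyclic carbon on C2.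

**Step 1**
Reactants: 1 1-(4-hydroxy-3-iodophenyl)ethan-1-one
Product: 2 4-acetyl-2-iodophenyl acetate
Conditions: Ac2O, pyridine, DMAP (cat.), CH2Cl2, 0 °C to 23 °C
Reagents that add atoms: acetic anhydride CC(=O)OC(C)=O
Why: DMAP-catalysed O-acetylation of the phenol; the acetate masks O1 through steps 2 to 4 and is the acetyl group that the key step hands on to O–C3.

**Step 2**
Reactants: 2 4-acetyl-2-iodophenyl acetate; 3 2-methylbut-3-yn-2-ol
Product: 4 4-acetyl-2-(3-hydroxy-3-methylbut-1-yn-1-yl)phenyl acetate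
Conditions: PdCl2(PPh3)2 (2 mol%), CuI (4 mol%), Et3N, THF, 23 °C
Reagents that add atoms: none
Why: Sonogashira coupling of the aryl iodide with the terminal alkyne; the O-acetyl group keeps an ortho-alkynylphenoxide from cyclising to a benzofuran.

**Step 3**
Reactants: 4 4-acetyl-2-(3-hydroxy-3-methylbut-1-yn-1-yl)phenyl acetate
Product: 5 4-acetyl-2-[(1Z)-3-hydroxy-3-methylbut-1-en-1-yl]phenyl acetate
Conditions: H2 (1 atm), Pd/CaCO3 poisoned with Pb(OAc)2 (Lindlar catalyst), quinoline, EtOAc, 23 °C
Reagents that add atoms: none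
Why: Lindlar semihydrogenation should give the Z alkene by syn addition of hydrogen on the poisoned surface, leaving aryl ketone and ester untouched.

**Step 4**
Reactants: 5 4-acetyl-2-[(1Z)-3-hydroxy-3-methylbut-1-en-1-yl]phenyl acetate
Product: 6 4-acetyl-2-[(2S,3S)-3-(2-hydroxypropan-2-yl)oxiran-2-yl]phenyl acetate (cis-oxirane)
Conditions: (S,S)-(salen)MnCl [(S,S)-N,N′-bis(3,5-di-tert-butylsalicylidene)-1,2-cyclohexanediaminomanganese chloride, trivalent manganese] (5 mol%), NMO, mCPBA, CH2Cl2, −78 °C
Reagents that add atoms: 3-chloroperoxybenzoic acid OOC(=O)c1cccc(Cl)c1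
Why: Jacobsen–Katsuki epoxidation of a cis-disubstituted aryl alkene with a quaternary oxygenated allylic carbon (the open-chain counterpart of a 2,2-dimethylchromene); the (S,S) catalyst is expected, by analogy with cis-β-methylstyrene, indene and the chromenes, to give the (S)-benzylic carbon, so both oxirane stereocentres are set here under catalyst control.

**Step 5**
Reactants: 6 4-acetyl-2-[(2S,3S)-3-(2-hydroxypropan-2-yl)oxiran-2-yl]phenyl acetate
Product: 9 (2S,3S)-5-acetyl-2-(2-hydroxypropan-2-yl)-2,3-dihydro-1-benzofuran-3-yl acetate, via Payne-rearranged epoxy alkoxide 7 (not isolated), via phenoxide epoxy acetate 8 (not isolated)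
Conditions: NaH (0.2 equiv), anhydrous THF, 0 °C to 23 °C; then AcOH, aq. NH4Cl
Reagents that add atoms: none
Why: Proposed new method: the sodium alkoxide of the tertiary alcohol of 6 attacks C2 from the rear of the C2–O bond (Payne rearrangement, inversion at C2), which moves the oxirane to C1′–C2 and sets free the C3 alkoxide 7; 7 takes the acetyl group from the ortho aryl acetate through a six-membered transition state (driven by the alkoxide-to-phenoxide pKa gap) to give 8, whose phenoxide O1 opens the new oxirane at its secondary carbon C2 (second inversion), and the tertiary alkoxide so formed deprotonates the next molecule of 6, so the base is only a catalyst. The closest known reaction types are the Payne rearrangement of 2,3-epoxy alcohols with in situ opening of the rearranged epoxide, base-induced aryl-to-alkyl acyl migration, and the biomimetic phenoxide cyclisation of ortho-(2,3-epoxy-3-methylbutyl)phenols to 2-(2-hydroxypropan-2-yl)-2,3-dihydrobenzofurans; joining them in one catalytic isomerisation is the new element. The transient 2,2-dimethyloxirane closes 3-exo-tet and the dihydrofuran ring closes 5-exo-tet (O1 on C2, leaving oxygen on exocyclic C1′). No stereocentre is made from a prochiral atom: the C3–O bond is never broken, so C3 keeps its configuration from step 4, and C2 is inverted twice, so O1 ends where the oxirane oxygen stood and the cis-oxirane maps onto the 2,3-trans ring, (2S,3S) by CIP. The step needs O1 to stay masked while the oxirane is benzylic, attack of O1 at C2 and not at C1′ (6-endo, chromane), and no ionisation at C3 once the phenoxide is free: the aryl acetate can be cleaved only by the C3 alkoxide that the Payne step creates, SN2 opening under basic conditions prefers the secondary over the quaternary oxirane carbon, and the acetyl group para to O1 makes phenoxide 8 a poor donor for ortho-quinone-methide formation.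

**Step 6**
Reactants: 9 (2S,3S)-5-acetyl-2-(2-hydroxypropan-2-yl)-2,3-dihydro-1-benzofuran-3-yl acetate
Product: 10 (2R,3S)-5-acetyl-2-(prop-1-en-2-yl)-2,3-dihydro-1-benzofuran-3-yl acetate
Conditions: Burgess reagent (methyl N-(triethylammoniosulfonyl)carbamate), toluene, 50 °C
Reagents that add atoms: none
Why: Burgess dehydration (syn elimination of the sulfamate ester) of the tertiary alcohol, in which six unhindered methyl hydrogens compete with one C2–H that is inductively deactivated by O1 and the acetoxy carbon, as in the dehydration of related 2-(2-hydroxypropan-2-yl)dihydrobenzofurans to isopropenyl compounds; C2 is untouched and its descriptor changes from S to R only through CIP priorities.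

**Step 7**
Reactants: 10 (2R,3S)-5-acetyl-2-(prop-1-en-2-yl)-2,3-dihydro-1-benzofuran-3-yl acetate
Product: 11 (2R,3S)-5-[(1R)-1-hydroxyethyl]-2-(prop-1-en-2-yl)-2,3-dihydro-1-benzofuran-3-yl acetate
Conditions: RuCl[(R,R)-TsDPEN](p-cymene) (1 mol%), HCO2H/Et3N (5:2), DMF, 30 °C
Reagents that add atoms: none
Why: Noyori–Ikariya asymmetric transfer hydrogenation of the aryl methyl ketone; the (R,R) catalyst should give the (R)-1-arylethanol under catalyst control, as with 4-methoxyacetophenone, and acetate and alkene are inert.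

**Step 8**
Reactants: 11 (2R,3S)-5-[(1R)-1-hydroxyethyl]-2-(prop-1-en-2-yl)-2,3-dihydro-1-benzofuran-3-yl acetate; 12 angelic acid, (2Z)-2-methylbut-2-enoic acid
Product: 14 (1R)-1-[(2R,3S)-3-acetoxy-2-(prop-1-en-2-yl)-2,3-dihydro-1-benzofuran-5-yl]ethyl (2Z)-2-methylbut-2-enoate, via mixed anhydride 13 (not isolated)
Conditions: 12, 2,4,6-trichlorobenzoyl chloride, Et3N, toluene, 23 °C; then 11, toluene, 75 °C
Reagents that add atoms: none
Why: Yamaguchi-type acylation through the angelic 2,4,6-trichlorobenzoic mixed anhydride without DMAP, the protocol known to transfer the angeloyl group without Z-to-E isomerisation; the carbinol is acylated with retention.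

**Step 9**
Reactants: 14 (1R)-1-[(2R,3S)-3-acetoxy-2-(prop-1-en-2-yl)-2,3-dihydro-1-benzofuran-5-yl]ethyl (2Z)-2-methylbut-2-enoate
Product: 15 (1R)-1-[(2R,3S)-3-acetoxy-2-(3-hydroxyprop-1-en-2-yl)-2,3-dihydro-1-benzofuran-5-yl]ethyl (2Z)-2-methylbut-2-enoate
Conditions: SeO2 (0.3 equiv), t-BuOOH (2 equiv, in decane), CH2Cl2, 23 °C
Reagents that add atoms: tert-butyl hydroperoxide CC(C)(C)OO (oxygen delivered through catalytic SeO2, O=[Se]=O)
Why: Sharpless SeO2/t-BuOOH allylic hydroxylation (ene reaction, then [2,3]-shift) of the 1,1-disubstituted alkene at its methyl group, as in the oxidation of the isopropenyl-dihydrobenzofuran unit of rotenone to amorphigenin; the electron-poor angelate alkene should not react at 23 °C, and any aldehyde from over-oxidation is already compound 16.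

**Step 10**
Reactants: 15 (1R)-1-[(2R,3S)-3-acetoxy-2-(3-hydroxyprop-1-en-2-yl)-2,3-dihydro-1-benzofuran-5-yl]ethyl (2Z)-2-methylbut-2-enoate
Product: 16 (1R)-1-[(2R,3S)-3-acetoxy-2-(3-oxoprop-1-en-2-yl)-2,3-dihydro-1-benzofuran-5-yl]ethyl (2Z)-2-methylbut-2-enoate (target)
Conditions: activated MnO2 (excess), CH2Cl2, 23 °C
Reagents that add atoms: none
Why: Activated MnO2 oxidises only the primary allylic alcohol, under neutral conditions that should spare the enal (prone to SN2′ ring opening with nucleophiles), the angelate geometry and both benzylic esters.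

**Compound list**
1 | 1-(4-hydroxy-3-iodophenyl)ethan-1-one | CC(=O)c1ccc(O)c(I)c1 | starting material
2 | 4-acetyl-2-iodophenyl acetate | CC(=O)Oc1ccc(C(C)=O)cc1I | intermediate
3 | 2-methylbut-3-yn-2-ol | CC(C)(O)C#C | starting material
4 | 4-acetyl-2-(3-hydroxy-3-methylbut-1-yn-1-yl)phenyl acetate | CC(=O)Oc1ccc(C(C)=O)cc1C#CC(C)(C)O | intermediate
5 | 4-acetyl-2-[(1Z)-3-hydroxy-3-methylbut-1-en-1-yl]phenyl acetate | CC(=O)Oc1ccc(C(C)=O)cc1/C=C\C(C)(C)O | intermediate
6 | 4-acetyl-2-[(2S,3S)-3-(2-hydroxypropan-2-yl)oxiran-2-yl]phenyl acetate | CC(=O)Oc1ccc(C(C)=O)cc1[C@@H]2O[C@@H]2C(C)(C)O | intermediate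
7 | 4-acetyl-2-{(S)-[(2R)-3,3-dimethyloxiran-2-yl](hydroxy)methyl}phenyl acetate (present as its sodium alkoxide) | CC(=O)Oc1ccc(C(C)=O)cc1[C@H](O)[C@H]2OC2(C)C | intermediate (not isolated)
8 | (S)-(5-acetyl-2-hydroxyphenyl)[(2R)-3,3-dimethyloxiran-2-yl]methyl acetate (present as its sodium phenoxide) | CC(=O)c1ccc(O)c(c1)[C@H](OC(C)=O)[C@H]2OC2(C)C | intermediate (not isolated)
9 | (2S,3S)-5-acetyl-2-(2-hydroxypropan-2-yl)-2,3-dihydro-1-benzofuran-3-yl acetate (2,3-trans) | CC(C)(O)[C@H]1Oc2ccc(C(C)=O)cc2[C@@H]1OC(C)=O | intermediate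
10 | (2R,3S)-5-acetyl-2-(prop-1-en-2-yl)-2,3-dihydro-1-benzofuran-3-yl acetate | C=C(C)[C@H]1Oc2ccc(C(C)=O)cc2[C@@H]1OC(C)=O | intermediate
11 | (2R,3S)-5-[(1R)-1-hydroxyethyl]-2-(prop-1-en-2-yl)-2,3-dihydro-1-benzofuran-3-yl acetate | C=C(C)[C@H]1Oc2ccc([C@@H](C)O)cc2[C@@H]1OC(C)=O | intermediate
12 | angelic acid, (2Z)-2-methylbut-2-enoic acid | C/C=C(/C)C(=O)O | starting material
13 | (2Z)-2-methylbut-2-enoic 2,4,6-trichlorobenzoic anhydride | C/C=C(/C)C(=O)OC(=O)c1c(Cl)cc(Cl)cc1Cl | intermediate (not isolated)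
14 | (1R)-1-[(2R,3S)-3-acetoxy-2-(prop-1-en-2-yl)-2,3-dihydro-1-benzofuran-5-yl]ethyl (2Z)-2-methylbut-2-enoate | C=C(C)[C@H]1Oc2ccc([C@@H](C)OC(=O)/C(C)=C\C)cc2[C@@H]1OC(C)=O | intermediate
15 | (1R)-1-[(2R,3S)-3-acetoxy-2-(3-hydroxyprop-1-en-2-yl)-2,3-dihydro-1-benzofuran-5-yl]ethyl (2Z)-2-methylbut-2-enoate | C=C(CO)[C@H]1Oc2ccc([C@@H](C)OC(=O)/C(C)=C\C)cc2[C@@H]1OC(C)=O | intermediate
16 | (1R)-1-[(2R,3S)-3-acetoxy-2-(3-oxoprop-1-en-2-yl)-2,3-dihydro-1-benzofuran-5-yl]ethyl (2Z)-2-methylbut-2-enoate | C=C(C=O)[C@H]1Oc2ccc([C@@H](C)OC(=O)/C(C)=C\C)cc2[C@@H]1OC(C)=O | target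

**Step count and risks**
Total step count: 10. Longest linear sequence: 10 steps (1 to 16).

The three steps most likely to fail:

1. Step 5 (Proposed new method). The relay may leave its course at the stage of phenoxide 8, by loss of acetate from the benzylic C3 (ortho-quinone-methide formation, which scrambles C3), or in the product alkoxide, by wandering of the acetyl group to the tertiary oxygen. The fallback uses known chemistry and gives up the relay. It sets out from 6: NaOH (3 equiv) in water/THF at 23 °C saponifies the aryl acetate, and the Payne rearrangement and 5-exo opening then run in the dianion, in which the benzylic oxygen is an alkoxide and cannot leave. This should give the diol 1-[(2S,3S)-3-hydroxy-2-(2-hydroxypropan-2-yl)-2,3-dihydro-1-benzofuran-5-yl]ethan-1-one F1. Ac2O, pyridine and cat. DMAP at 0 °C should acetylate only the secondary hydroxyl, and the route is rejoined at 9.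

2. Step 4. Facial selectivity may be poor, or the cis alkene may leak to the trans-oxirane through the radical intermediate of the manganese-oxo pathway, which would end as the 2,3-cis ring. The fallback sets out from 5 and changes both alkene geometry and oxidant. Catalytic PhSSPh under irradiation isomerises 5 to 4-acetyl-2-[(1E)-3-hydroxy-3-methylbut-1-en-1-yl]phenyl acetate F2. Shi epoxidation (D-fructose-derived ketone, Oxone (2KHSO5·KHSO4·K2SO4), NaHCO3, MeCN/water, 0 °C), a concerted dioxirane transfer without loss of geometry, should give 4-acetyl-2-[(2R,3S)-3-(2-hydroxypropan-2-yl)oxiran-2-yl]phenyl acetate F3. NaOH in water/THF (saponification, Payne rearrangement, 5-exo opening) then leads to the 2,3-cis diol 1-[(2S,3R)-3-hydroxy-2-(2-hydroxypropan-2-yl)-2,3-dihydro-1-benzofuran-5-yl]ethan-1-one F4. Mitsunobu esterification with acetic acid (PPh3, DIAD, THF, 0 °C) inverts C3, leaves the tertiary alcohol alone, and rejoins the route at 9.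

3. Step 9. At the most advanced stage the selenium conditions may over-oxidise, attack other allylic or benzylic positions, or, through acidic selenium species, ionise the para-alkoxybenzylic angelate and expel acetic acid toward the aromatic benzofuran. The fallback sets out from 10 and moves the oxidation ahead of the sensitive groups. SeO2/t-BuOOH on the robust ketone 10 should give (2R,3S)-5-acetyl-2-(3-hydroxyprop-1-en-2-yl)-2,3-dihydro-1-benzofuran-3-yl acetate F5. TBSCl and imidazole in DMF give (2R,3S)-5-acetyl-2-[3-(tert-butyldimethylsilyloxy)prop-1-en-2-yl]-2,3-dihydro-1-benzofuran-3-yl acetate F6. Transfer hydrogenation as in step 7 gives (2R,3S)-2-[3-(tert-butyldimethylsilyloxy)prop-1-en-2-yl]-5-[(1R)-1-hydroxyethyl]-2,3-dihydro-1-benzofuran-3-yl acetate F7. Angeloylation as in step 8 gives (1R)-1-[(2R,3S)-3-acetoxy-2-[3-(tert-butyldimethylsilyloxy)prop-1-en-2-yl]-2,3-dihydro-1-benzofuran-5-yl]ethyl (2Z)-2-methylbut-2-enoate F8. HF·pyridine in THF at 0 °C removes the silyl group and rejoins the route at 15.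

Further compounds
F1 | step 5 | 1-[(2S,3S)-3-hydroxy-2-(2-hydroxypropan-2-yl)-2,3-dihydro-1-benzofuran-5-yl]ethan-1-one | CC(C)(O)[C@H]1Oc2ccc(C(C)=O)cc2[C@@H]1O
F2 | step 4 | 4-acetyl-2-[(1E)-3-hydroxy-3-methylbut-1-en-1-yl]phenyl acetate | CC(=O)Oc1ccc(C(C)=O)cc1/C=C/C(C)(C)O
F3 | step 4 | 4-acetyl-2-[(2R,3S)-3-(2-hydroxypropan-2-yl)oxiran-2-yl]phenyl acetate | CC(=O)Oc1ccc(C(C)=O)cc1[C@H]2O[C@@H]2C(C)(C)O
F4 | step 4 | 1-[(2S,3R)-3-hydroxy-2-(2-hydroxypropan-2-yl)-2,3-dihydro-1-benzofuran-5-yl]ethan-1-one | CC(C)(O)[C@H]1Oc2ccc(C(C)=O)cc2[C@H]1O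
F5 | step 9 | (2R,3S)-5-acetyl-2-(3-hydroxyprop-1-en-2-yl)-2,3-dihydro-1-benzofuran-3-yl acetate | C=C(CO)[C@H]1Oc2ccc(C(C)=O)cc2[C@@H]1OC(C)=O
F6 | step 9 | (2R,3S)-5-acetyl-2-[3-(tert-butyldimethylsilyloxy)prop-1-en-2-yl]-2,3-dihydro-1-benzofuran-3-yl acetate | C=C(CO[Si](C)(C)C(C)(C)C)[C@H]1Oc2ccc(C(C)=O)cc2[C@@H]1OC(C)=O
F7 | step 9 | (2R,3S)-2-[3-(tert-butyldimethylsilyloxy)prop-1-en-2-yl]-5-[(1R)-1-hydroxyethyl]-2,3-dihydro-1-benzofuran-3-yl acetate | C=C(CO[Si](C)(C)C(C)(C)C)[C@H]1Oc2ccc([C@@H](C)O)cc2[C@@H]1OC(C)=O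
F8 | step 9 | (1R)-1-[(2R,3S)-3-acetoxy-2-[3-(tert-butyldimethylsilyloxy)prop-1-en-2-yl]-2,3-dihydro-1-benzofuran-5-yl]ethyl (2Z)-2-methylbut-2-enoate | C=C(CO[Si](C)(C)C(C)(C)C)[C@H]1Oc2ccc([C@@H](C)OC(=O)/C(C)=C\C)cc2[C@@H]1OC(C)=O
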